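## Retrosynthetic overview
1. Butenolide numbering: O1, C2 (lactone C=O), C3 (C–OH), C4 (C–aryl), C5 (quaternary, S). Both benzene rings are bought, and the butenolide is the only ring made.
2. Last: both aryl–prenyl bonds are made by a double Stille coupling on a dibromide, after global O-demethylation. Each bromine holds the place of a prenyl group, and the methyl ethers come with the commercial aldehydes.
3. Ring: O1–C2 is made by O-acylation of a tertiary acyloin with methoxyacetyl chloride. C3=C4 then follows by intramolecular aldol condensation onto the aryl ketone.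
4. Key bond C4–C5: a carbene-catalysed enantioselective cross-benzoin. The aryl aldehyde carbon, as its Breslow acyl anion, attacks the ketone carbon of an arylpyruvate, and this alone sets C5.
5. The arylpyruvate comes from 3-bromo-4-methoxybenzaldehyde by Horner–Wadsworth–Emmons olefination and enamide hydrolysis.

The precatalyst enantiomer that leads to the (S)-acyloin is assigned by a test reaction. The sense is checked by X-ray (bromine anomalous dispersion) on the dibromo acyloin, and the two mirror-image precatalysts are equally available.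

## Route

Step 1
Reactants: 1 3-bromo-4-methoxybenzaldehyde; 2 methyl 2-[(tert-butoxycarbonyl)amino]-2-(dimethoxyphosphoryl)acetate (racemic)
Product: 4 methyl 3-(3-bromo-4-methoxyphenyl)-2-oxopropanoate (keto/enol mixture), via Boc enamide 3 (not isolated)
Conditions: DBU (1.2 equiv), CH2Cl2, 0 °C → rt; then CF3CO2H, rt; then H2O, rt
Reagents that add atoms: phosphonate 2, COC(=O)C(NC(=O)OC(C)(C)C)P(=O)(OC)OC; water, O
Why: Horner–Wadsworth–Emmons olefination gives the Z-enamide, and acidolysis of its Boc group frees a primary enamine whose imine tautomer is hydrolysed to the α-keto ester, so the aldehyde becomes the pyruvate in one flask with no stereocentre involved.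

Step 2
Reactants: 4 methyl 3-(3-bromo-4-methoxyphenyl)-2-oxopropanoate; 5 3-bromo-4,5-dimethoxybenzaldehyde
Product: 6 methyl (2S)-2-[(3-bromo-4-methoxyphenyl)methyl]-3-(3-bromo-4,5-dimethoxyphenyl)-2-hydroxy-3-oxopropanoate
Conditions: cis-2-(pentafluorophenyl)-5a,10b-dihydro-4H,6H-indeno[2,1-b][1,2,4]triazolo[4,3-d][1,4]oxazin-2-ium tetrafluoroborate (C18H11BF9N3O, 15 mol %, enantiomer chosen for the configuration of 6), iPr2NEt (15 mol %), 4 Å MS, toluene, 0 °C; 5 (1.5 equiv) in the flask, 4 added over 10 h
Reagents that add atoms: none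
Why: Proposed new method: the carbene adds to 5 and proton transfer gives the Breslow enaminol, an aroyl anion equivalent whose carbon attacks the ketone carbon of the small keto fraction of 4 (two carbonyl carbons joined), the indane wall of the catalyst and an O–H···O=C contact leaving one ketone face open so that the quaternary carbinol centre forms as (S), while homo-benzoin of 5 is reversible, only catalytic weak base is present and slow addition keeps 4 dilute so that its aldol pathways lag behind; the closest known reaction type is the triazolylidene-catalysed enantioselective aldehyde–α-ketoester cross-benzoin reaction, which already tolerates rapidly enolising β-halo α-keto esters.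

Step 3
Reactants: 6 the (S)-acyloin; 7 methoxyacetyl chloride
Product: 8 methyl (2S)-2-[(3-bromo-4-methoxyphenyl)methyl]-3-(3-bromo-4,5-dimethoxyphenyl)-2-[(methoxyacetyl)oxy]-3-oxopropanoate
Conditions: 7 (3 equiv), Et3N (4 equiv), 4-(dimethylamino)pyridine (0.5 equiv), CH2Cl2, 0 °C → rt
Reagents that add atoms: methoxyacetyl chloride 7, COCC(=O)Cl
Why: Nucleophile-catalysed O-acylation (partly through methoxyketene) esterifies the hindered tertiary carbinol, brings in C2 and C3 at the final oxidation level, and leaves the fully substituted (S) centre untouched while removing the free hydroxyl that any retro-benzoin cleavage would need.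

Step 4
Reactants: 8 the methoxyacetate ester
Product: 11 methyl (2S)-2-[(3-bromo-4-methoxyphenyl)methyl]-3-(3-bromo-4,5-dimethoxyphenyl)-4-methoxy-5-oxo-2,5-dihydrofuran-2-carboxylate, via lithium aldolate 9 (not isolated), via aldol trifluoroacetate 10 (not isolated)
Conditions: LiN(SiMe3)2 (1.2 equiv), THF, −78 °C; then (CF3CO)2O (2.5 equiv), −78 °C; then DBU (5 equiv), −78 → 0 °C
Reagents that add atoms: lithium bis(trimethylsilyl)amide, [Li+].C[Si](C)(C)[N-][Si](C)(C)C (lithium, in 9 only); trifluoroacetic anhydride, O=C(OC(=O)C(F)(F)F)C(F)(F)F (trifluoroacetyl group, in 10 only)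
Why: Intramolecular aldol condensation under kinetic control, in which the lithium ester enolate closes the five-membered ring onto the aryl ketone (far more electrophilic at −78 °C than the neighbouring methyl ester, so Dieckmann closure to a tetronate is avoided), the aldolate is trapped as its trifluoroacetate and E1cB elimination gives the 3-methoxybutenolide, erasing the two transient stereocentres and leaving C5 as set.

Step 5
Reactants: 11 the tetramethyl ether
Product: 12 methyl (2S)-2-[(3-bromo-4-hydroxyphenyl)methyl]-3-(3-bromo-4,5-dihydroxyphenyl)-4-hydroxy-5-oxo-2,5-dihydrofuran-2-carboxylate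
Conditions: BBr3 (8 equiv), CH2Cl2, −78 → 0 °C; then H2O, 0 °C
Reagents that add atoms: none
Why: Lewis acid ether cleavage (bromide attack on the methyl groups of the boron-complexed aryl and enol ethers) frees three phenols and the enol, while the hindered and less basic methyl ester, the lactone, both aryl bromides and the quaternary centre survive at or below 0 °C, and no acid-sensitive prenyl group is yet present.

Step 6
Reactants: 12 the dibromo tetraol; 13 tributyl(3-methylbut-2-en-1-yl)stannane
Product: 16 methyl (2S)-3-[3,4-dihydroxy-5-(3-methylbut-2-en-1-yl)phenyl]-4-hydroxy-2-{[4-hydroxy-3-(3-methylbut-2-en-1-yl)phenyl]methyl}-5-oxo-2,5-dihydrofuran-2-carboxylate (target), via persilylated dibromide 14 (not isolated), via persilylated diprenyl compound 15 (not isolated)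
Conditions: N,O-bis(trimethylsilyl)acetamide (8 equiv), toluene, 60 °C; then 13 (3 equiv), Pd(PPh3)4 (10 mol %), 105 °C; then MeOH, aq citric acid, rt
Reagents that add atoms: stannane 13, CCCC[Sn](CCCC)(CCCC)CC=C(C)C; N,O-bis(trimethylsilyl)acetamide, CC(=N[Si](C)(C)C)O[Si](C)(C)C (silyl groups, in 14 and 15 only)
Why: Transient persilylation masks the acidic enol and the phenols (which would protonate the allylstannane and chelate palladium), a double Migita–Kosugi–Stille coupling then replaces both bromines with reductive elimination at the unhindered allyl terminus giving linear prenyl groups, and mild acidic methanolysis removes the trimethylsilyl groups without cyclising the ortho-prenylphenols or touching C5.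

## Compound list
1 | 3-bromo-4-methoxybenzaldehyde | COc1ccc(C=O)cc1Br | starting material
2 | methyl 2-[(tert-butoxycarbonyl)amino]-2-(dimethoxyphosphoryl)acetate (racemic) | COC(=O)C(NC(=O)OC(C)(C)C)P(=O)(OC)OC | starting material
3 | methyl (Z)-3-(3-bromo-4-methoxyphenyl)-2-[(tert-butoxycarbonyl)amino]prop-2-enoate | COC(=O)/C(NC(=O)OC(C)(C)C)=C/c1ccc(OC)c(Br)c1 | intermediate
4 | methyl 3-(3-bromo-4-methoxyphenyl)-2-oxopropanoate | COC(=O)C(=O)Cc1ccc(OC)c(Br)c1 | intermediate
5 | 3-bromo-4,5-dimethoxybenzaldehyde | COc1cc(C=O)cc(Br)c1OC | starting material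
6 | methyl (2S)-2-[(3-bromo-4-methoxyphenyl)methyl]-3-(3-bromo-4,5-dimethoxyphenyl)-2-hydroxy-3-oxopropanoate | COC(=O)[C@@](C(=O)c1cc(OC)c(OC)c(Br)c1)(Cc1ccc(OC)c(Br)c1)O | intermediate
7 | methoxyacetyl chloride | COCC(=O)Cl | starting material
8 | methyl (2S)-2-[(3-bromo-4-methoxyphenyl)methyl]-3-(3-bromo-4,5-dimethoxyphenyl)-2-[(methoxyacetyl)oxy]-3-oxopropanoate | COC(=O)[C@@](C(=O)c1cc(OC)c(OC)c(Br)c1)(Cc1ccc(OC)c(Br)c1)OC(=O)COC | intermediate
9 | lithium alkoxide of methyl (2S)-2-[(3-bromo-4-methoxyphenyl)methyl]-3-(3-bromo-4,5-dimethoxyphenyl)-3-hydroxy-4-methoxy-5-oxooxolane-2-carboxylate (two further ring stereocentres unassigned, erased in the same step) | [Li+].COC(=O)[C@@]1(Cc2ccc(OC)c(Br)c2)OC(=O)C(OC)C1([O-])c1cc(OC)c(OC)c(Br)c1 | intermediate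
10 | methyl (2S)-2-[(3-bromo-4-methoxyphenyl)methyl]-3-(3-bromo-4,5-dimethoxyphenyl)-4-methoxy-5-oxo-3-[(trifluoroacetyl)oxy]oxolane-2-carboxylate (two further ring stereocentres unassigned, erased in the same step) | COC(=O)[C@@]1(Cc2ccc(OC)c(Br)c2)OC(=O)C(OC)C1(OC(=O)C(F)(F)F)c1cc(OC)c(OC)c(Br)c1 | intermediate
11 | methyl (2S)-2-[(3-bromo-4-methoxyphenyl)methyl]-3-(3-bromo-4,5-dimethoxyphenyl)-4-methoxy-5-oxo-2,5-dihydrofuran-2-carboxylate | COC(=O)[C@@]1(Cc2ccc(OC)c(Br)c2)OC(=O)C(OC)=C1c1cc(OC)c(OC)c(Br)c1 | intermediate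
12 | methyl (2S)-2-[(3-bromo-4-hydroxyphenyl)methyl]-3-(3-bromo-4,5-dihydroxyphenyl)-4-hydroxy-5-oxo-2,5-dihydrofuran-2-carboxylate | COC(=O)[C@@]1(Cc2ccc(O)c(Br)c2)OC(=O)C(O)=C1c1cc(O)c(O)c(Br)c1 | intermediate
13 | tributyl(3-methylbut-2-en-1-yl)stannane | CCCC[Sn](CCCC)(CCCC)CC=C(C)C | starting material
14 | methyl (2S)-2-{[3-bromo-4-(trimethylsilyloxy)phenyl]methyl}-3-[3-bromo-4,5-bis(trimethylsilyloxy)phenyl]-5-oxo-4-(trimethylsilyloxy)-2,5-dihydrofuran-2-carboxylate | COC(=O)[C@@]1(Cc2ccc(O[Si](C)(C)C)c(Br)c2)OC(=O)C(O[Si](C)(C)C)=C1c1cc(O[Si](C)(C)C)c(O[Si](C)(C)C)c(Br)c1 | intermediate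
15 | methyl (2S)-2-{[3-(3-methylbut-2-en-1-yl)-4-(trimethylsilyloxy)phenyl]methyl}-3-[3-(3-methylbut-2-en-1-yl)-4,5-bis(trimethylsilyloxy)phenyl]-5-oxo-4-(trimethylsilyloxy)-2,5-dihydrofuran-2-carboxylate | COC(=O)[C@@]1(Cc2ccc(O[Si](C)(C)C)c(CC=C(C)C)c2)OC(=O)C(O[Si](C)(C)C)=C1c1cc(O[Si](C)(C)C)c(O[Si](C)(C)C)c(CC=C(C)C)c1 | intermediate
16 | methyl (2S)-3-[3,4-dihydroxy-5-(3-methylbut-2-en-1-yl)phenyl]-4-hydroxy-2-{[4-hydroxy-3-(3-methylbut-2-en-1-yl)phenyl]methyl}-5-oxo-2,5-dihydrofuran-2-carboxylate | COC(=O)[C@@]1(Cc2ccc(O)c(CC=C(C)C)c2)OC(=O)C(O)=C1c1cc(O)c(O)c(CC=C(C)C)c1 | target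

## Step count and weak points
Total step count: 6. Longest linear sequence: 6 (1 → 4 → 6 → 8 → 11 → 12 → 16). All other partners are bought.

**Step 2 is the most likely to fail.**
- Failure mode: the enolate of 4 can condense with 5 or with itself (aldol, then lactonisation) faster than the carbene cycle turns over, or the ee may be modest.
- Idea of the fallback: it keeps the same bond and the same reversed polarity but carries the aroyl anion as a nitronate. The nitronate precursor is more acidic than 4, so the amine catalyst is never free to enolise the pyruvate, and no aldehyde is in the flask.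
- Course: the fallback sets out from 5, which with NH2OH·HCl and NaOAc gives (E)-3-bromo-4,5-dimethoxybenzaldehyde oxime F1. NaBO3·4H2O in acetic acid oxidises this to 1-bromo-2,3-dimethoxy-5-(nitromethyl)benzene F2. 9-O-Benzylcupreine or 9-O-benzylcupreidine, whichever pseudo-enantiomer gives the needed sense, adds F2 to 4 in an asymmetric nitroaldol reaction at −20 °C. This gives methyl (2S)-2-[(3-bromo-4-methoxyphenyl)methyl]-3-(3-bromo-4,5-dimethoxyphenyl)-2-hydroxy-3-nitropropanoate F3, whose nitro-bearing centre does not matter. Buffered aqueous TiCl3/NH4OAc (reductive Nef reaction) then turns CH–NO2 into C=O, and the route is rejoined at 6.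

**Step 6 is second.**
- Failure mode: incomplete silylation would let the enol destroy the stannane. Two hindered, electron-rich bromides must both couple, and some branched (reverse-prenyl) product is possible.
- Course: the fallback sets out from 12 and uses isolable protection plus a two-stage build-up of the prenyl group. TBSCl and imidazole in DMF give the tetrakis(tert-butyldimethylsilyl) ether of the dibromide F6. Allyltributylstannane with Pd(PPh3)4 in toluene at 100 °C gives the tetrasilylated diallyl compound F7, where no regiochemical question arises. Cross-metathesis with 2-methylbut-2-ene and the second-generation Grubbs catalyst gives the tetrasilylated diprenyl compound F8. Et3N·3HF in THF then returns to the route at 16.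

**Step 4 is third.**
- Failure mode: the crowded aldolate may revert or resist trapping, and on warming the enolate can leak into Dieckmann closure on the methyl ester.
- Course: the fallback sets out from 6 and replaces the aldol condensation by an olefination that is irreversible and ketone-selective. Commercial methyl 2-(dimethoxyphosphoryl)-2-methoxyacetate is saponified with one equivalent of LiOH to 2-(dimethoxyphosphoryl)-2-methoxyacetic acid F4. This is coupled to 6 with dicyclohexylcarbodiimide and 4-(dimethylamino)pyridine to give the phosphonoacetate ester of the acyloin F5. LiCl/DBU in MeCN (intramolecular Horner–Wadsworth–Emmons reaction) closes the ring and returns to the route at 11.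

## Further compounds
F1 | step 2 | (E)-3-bromo-4,5-dimethoxybenzaldehyde oxime | COc1cc(/C=N/O)cc(Br)c1OC
F2 | step 2 | 1-bromo-2,3-dimethoxy-5-(nitromethyl)benzene | COc1cc(C[N+](=O)[O-])cc(Br)c1OC
F3 | step 2 | methyl (2S)-2-[(3-bromo-4-methoxyphenyl)methyl]-3-(3-bromo-4,5-dimethoxyphenyl)-2-hydroxy-3-nitropropanoate (C3 epimers) | COC(=O)[C@@](C([N+](=O)[O-])c1cc(OC)c(OC)c(Br)c1)(Cc1ccc(OC)c(Br)c1)O
F4 | step 4 | 2-(dimethoxyphosphoryl)-2-methoxyacetic acid | COC(C(=O)O)P(=O)(OC)OC
F5 | step 4 | methyl (2S)-2-[(3-bromo-4-methoxyphenyl)methyl]-3-(3-bromo-4,5-dimethoxyphenyl)-2-{[2-(dimethoxyphosphoryl)-2-methoxyacetyl]oxy}-3-oxopropanoate | COC(=O)[C@@](C(=O)c1cc(OC)c(OC)c(Br)c1)(Cc1ccc(OC)c(Br)c1)OC(=O)C(OC)P(=O)(OC)OC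
F6 | step 6 | methyl (2S)-2-{[3-bromo-4-(tert-butyldimethylsilyloxy)phenyl]methyl}-3-[3-bromo-4,5-bis(tert-butyldimethylsilyloxy)phenyl]-4-(tert-butyldimethylsilyloxy)-5-oxo-2,5-dihydrofuran-2-carboxylate | COC(=O)[C@@]1(Cc2ccc(O[Si](C)(C)C(C)(C)C)c(Br)c2)OC(=O)C(O[Si](C)(C)C(C)(C)C)=C1c1cc(O[Si](C)(C)C(C)(C)C)c(O[Si](C)(C)C(C)(C)C)c(Br)c1
F7 | step 6 | methyl (2S)-2-{[3-allyl-4-(tert-butyldimethylsilyloxy)phenyl]methyl}-3-[3-allyl-4,5-bis(tert-butyldimethylsilyloxy)phenyl]-4-(tert-butyldimethylsilyloxy)-5-oxo-2,5-dihydrofuran-2-carboxylate | COC(=O)[C@@]1(Cc2ccc(O[Si](C)(C)C(C)(C)C)c(CC=C)c2)OC(=O)C(O[Si](C)(C)C(C)(C)C)=C1c1cc(O[Si](C)(C)C(C)(C)C)c(O[Si](C)(C)C(C)(C)C)c(CC=C)c1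
F8 | step 6 | methyl (2S)-2-{[4-(tert-butyldimethylsilyloxy)-3-(3-methylbut-2-en-1-yl)phenyl]methyl}-3-[3,4-bis(tert-butyldimethylsilyloxy)-5-(3-methylbut-2-en-1-yl)phenyl]-4-(tert-butyldimethylsilyloxy)-5-oxo-2,5-dihydrofuran-2-carboxylate | COC(=O)[C@@]1(Cc2ccc(O[Si](C)(C)C(C)(C)C)c(CC=C(C)C)c2)OC(=O)C(O[Si](C)(C)C(C)(C)C)=C1c1cc(O[Si](C)(C)C(C)(C)C)c(O[Si](C)(C)C(C)(C)C)c(CC=C(C)C)c1
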